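The rate constants were chosen freely; the flask was simulated.

You start from the amounts: 0.20 M of electrophile stands against 0.240 M of nucleophile, so on paper the electrophile is the reagent charged in the smaller amount.

    electrophile + nucleophile → acid set free + product (k1 = 0.031 L mol⁻¹ min⁻¹)
    nucleophile + acid set free ⇌ protonated nucleophile, settled at all times (K2 = 15000 L mol⁻¹)
    acid set free + free base ⇌ salt of the base, settled at all times (K3 = 2500 L mol⁻¹)
    nucleophile + acid set free ⇌ idle adduct, settled at all times (K4 = 11 L mol⁻¹)
    acid set free + scavenger → scavenged by-product (k5 = 0.19 L mol⁻¹ min⁻¹)
    2 electrophile → homo dimer (k6 = 9.7 × 10⁻⁵ L mol⁻¹ min⁻¹)
    electrophile ⇌ dormant form (K7 = 1.1, k7 = 0.0029 min⁻¹)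
all flasks: electrophile 0.20 M; nucleophile 0.240 M; scavenger 0.160 M; time 10 h
- ochre: free base 0.300 M
- grey: free base 0.390 M
- part of the electrophile that has reacted at the end, ochre
- part of the electrophile that has reacted at the end, grey
- what raising the concentration of free base from its lowest to its highest value here does to the part of the electrophile that has reacted (changes below 5 percentage points count as none) (it falls / it rises / no change)
- in percentages every species weighs as the electrophile in it: one homo dimer counts as two
- for acid set free the idle adduct is counted in
- a step written with two of one species runs at k times the square of its concentration and takes two of it each time
- what has gone from electrophile into another species counts as reacted, even if it can come back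
- run time (ochre): 10 h

Write the balance of the electrophile: the charge is free electrophile, dormant form, product and twice the homo dimer. To fill it in, go down the time scales of ochre at the start.

The acid bindings come first, being kept at balance. Each binding constant times its partner's concentration gives a bid for the acid: nucleophile 3600, free base 750, idle adduct 2.6. At the start the nucleophile therefore takes more of the acid than the free base, a share f = 0.828. So a coupling at the start costs a price π, one nucleophile coupled plus f protonated, which is 1.83.

Coupling comes next: the electrophile's half-life by this step at the start is 1.55 h, shorter than the 4.0 h of the forward dormant step alone. Both are shorter than the run, so as an estimate I let the electrophile and the dormant form stand at their balance, 1.1.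

Far below lie the homo dimer, at 430 h, and the scavenger, which meets free acid and so, at the starting concentrations, takes bound acid on a half-life of 1650 h. I drop both.

Define, for ochre, the stall product P★ = 0.131 M, the charged nucleophile divided by π, which is the product that charge pays for at the starting price. It is less than the electrophile charged, so in this estimate the nucleophile acts as limiting reagent. P★ is an estimate, not a bound: π is the price at the start. Taking P★ as coupled and dividing the rest of the electrophile between free and dormant, I reckon 83.6% reacted for ochre. For grey, P★ = 0.134 M gives 84.4%, so the trend is no change.

The forecast gave 82.5% (79% to 86%) for ochre, 83.5% (80% to 87%) for grey and no change, since more base “frees only slightly more nucleophile”.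

The simulation gives 84.6% for ochre and 85.2% for grey, a change of 0.59 percentage points, so no change.

In ochre at 10.0 h, the forward dormant half-life of 4.0 h is shorter than the nucleophile's coupling half-life of 12 h. Product there stands at 62.8% of the electrophile charged, against 65.5% for P★, with 20% of the nucleophile left. Now take ochre with 0.80 M of electrophile: P★ stays 0.131 M, which is 16.4% of that charge, so the same balance gives 60.2%. The computed flask gives 65.1%, with product at 25.4% and 1.8% of the nucleophile left.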